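The numbers of this flask are those of an exercise; no experiment stands behind them.

Slowness was my first question about two flasks in which a solid electrophile dissolves and meets a nucleophile that also binds the acid set free.

| flask | solid electrophile | nucleophile | time |
|---|---|---|---|
| midnight | 0.10 M | 0.120 M | 4.0 min |
| winter | 0.10 M | 0.160 M | 4.0 min |

    electrophile + nucleophile ⇌ acid set free + target (K1 = 0.34, k1 = 0.618 L mol⁻¹ s⁻¹)
    nucleophile + acid set free ⇌ protonated nucleophile, settled at all times (K2 = 930 L mol⁻¹)
    solid electrophile ⇌ electrophile, rate k3*(cs3 - [electrophile]) while solid is left; crystals form when [electrophile] > cs3 (cs3 = 0.055 M, k3 = 0.0353 s⁻¹)
    nucleophile + target → over-reaction product (k4 = 0.00398 L mol⁻¹ s⁻¹)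

- as a solid, counted per litre of solution: solid electrophile
- at the start none of the solid electrophile is in solution
- what has only dissolved of solid electrophile counts as not reacted
- run time (midnight): 4.0 min

- part of the solid electrophile that has reacted (what has only dissolved counts as not reacted) at the end, midnight
- part of the solid electrophile that has reacted (what has only dissolved counts as not reacted) at the end, winter
- what raising the concentration of nucleophile from its lowest to its highest value here does to the part of the solid electrophile that has reacted (what has only dissolved counts as not reacted) (changes below 5 percentage points count as none) (it rises / no change / it falls)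

In midnight the electrophile had a half-life of 0.16 min by the forward first step, with the nucleophile as charged, and the dissolution coefficient gave a time of 0.472 min, both shorter than the run. The target's half-life in midnight by over-reaction, with the nucleophile as charged, was 24 min, longer than the run. So I reckoned the end state of the first two steps and set over-reaction aside.

I took the acid as bound, so each electrophile reacted cost 2 nucleophile. Half the charge, 0.0600 M in midnight and 0.0800 M in winter, was less than the electrophile charged, which made the nucleophile the limiting reagent. Multiplying the two balances gave K = 316 L mol⁻¹, and then:

r = c(target)/c(nucleophile) = √(K·c(electrophile))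

c(target) = charge·r/(1 + 2r)

I iterated from c(electrophile) = solid charged minus half the nucleophile:

midnight: r = 3.56, 3.87, 3.85; c(target) = 0.0531 M

winter: r = 2.51, 3.24, 3.11; c(target) = 0.0689 M

The electrophile left, 0.0469 M in midnight and 0.0311 M in winter, lay below the solubility 0.055 M, so I let the solid dissolve completely in both flasks.

This balance ratio, target per free nucleophile, had one weak link, the bound acid. The second balance, with bound nucleophile taken equal to target, leaves c(acid set free) = r/930, and each free acid spares a nucleophile:

c(target) = (charge + c(acid set free))·r/(1 + 2r)

That raised my figures to 54.9% for midnight and 70.4% for winter, with winter the higher by 16 percentage points.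

The forecast gave 54.5% (52% to 57%) for midnight and 70% (67% to 73%) for winter, with the verdict it rises, holding that “each unit of conversion costs nearly two units of nucleophile”.

Midnight gave 54.7% reacted and winter 69.9%; the part reacted: it rises, by 15 points.

The ratio also gave midnight's free acid as 0.00414 M, and midnight held 0.00396 M at 4.00 min. I then took a neighbour of winter charged with 0.064 M of nucleophile. There the solid charged minus half the nucleophile, 0.0680 M, lay above the solubility, so I held c(electrophile) at the solubility and r = 4.17. The same line gave 30.6% reacted, with 14.4% of the charge reckoned still solid. The neighbour gave 30.6% reacted and 14.5% solid at 4.00 min.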